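**Plan**
Rings: A = benzo ring of the benzofuran, B = resorcinol ring on C3, C = catechol ring on C2, D = resorcinol ring of the styryl arm.
Retrosynthesis: cut the C5–vinyl bond (Heck), then the C3–ring B bond (back to a C3 carboxylate), then C3–C3a (back to a flavanone whose C4 is the carboxyl carbon), and last C2–ring C (conjugate addition to 6-bromochromone).
Enabling feature: O1–C2 with ring C and the 2S configuration is the O1–C2 edge of a natural-series (2S)-flavanone; shifting ring A carbon C4a from the carbonyl carbon C4 to the neighbouring CH2 contracts the pyranone to the dihydrofuran and leaves C4 as an ester handle on C3.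
Forward: ring C boronic acid, then the flavanone (pyranone ring from the chromone), then the five-membered ring by trivalent-iodine ring contraction, then the stilbene, then ring B by nickel decarboxylative arylation, then demethylation and detosylation.
Stereochemistry: C2 comes from ligand-controlled palladium conjugate addition; C3 is set trans by C2, first in the ring contraction and finally in the radical arylation; the E alkene comes from the Heck reaction.

Key step: step 5

Assumption: the facial sense of t-BuPyOx on chromones is taken to follow that known for β-substituted cyclohexenones, where the (S)-ligand puts the aryl group on the face that corresponds to 2R in a chroman-4-one; the (R)-ligand is therefore specified for the 2S series, and its antipode would be used should the sense prove opposite.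

Ts = 4-methylbenzenesulfonyl throughout.

**Step 1**
Reactants: 1 4-bromocatechol
Product: 2 4-bromo-1,2-phenylene bis(4-methylbenzenesulfonate)
Conditions: TsCl (2.2 equiv), Et3N, DMAP (cat.), CH2Cl2, 0 °C → rt
Reagents that add atoms: p-toluenesulfonyl chloride, Cc1ccc(S(=O)(=O)Cl)cc1
Why: Sulfonylation of both phenols under amine/DMAP catalysis gives the bis-tosylate, which makes ring C electron-poor for the later rearrangement and is inert to the palladium and nickel steps that follow.

**Step 2**
Reactants: 2 4-bromo-1,2-phenylene bis(4-methylbenzenesulfonate)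
Product: 3 4-(4,4,5,5-tetramethyl-1,3,2-dioxaborolan-2-yl)-1,2-phenylene bis(4-methylbenzenesulfonate)
Conditions: B2pin2, PdCl2(dppf) (3 mol %), KOAc, 1,4-dioxane, 85 °C
Reagents that add atoms: bis(pinacolato)diboron, CC1(C)OB(OC1(C)C)B1OC(C)(C)C(C)(C)O1
Why: Miyaura borylation, in which zerovalent palladium inserts selectively into the C–Br bond because aryl tosylates do not undergo oxidative addition with the dppf catalyst under acetate conditions.

**Step 3**
Reactants: 3 4-(4,4,5,5-tetramethyl-1,3,2-dioxaborolan-2-yl)-1,2-phenylene bis(4-methylbenzenesulfonate)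
Product: 4 [3,4-bis(tosyloxy)phenyl]boronic acid
Conditions: NaIO4, NH4OAc, acetone/H2O, rt
Reagents that add atoms: water, O
Why: Oxidative cleavage of the pinacol released in the hydrolysis equilibrium by periodate drives the boronate to the free boronic acid needed for transmetalation to cationic divalent palladium in the next step.

**Step 4**
Reactants: 5 6-bromochromone; 4 [3,4-bis(tosyloxy)phenyl]boronic acid
Product: 6 (2S)-6-bromo-2-[3,4-bis(tosyloxy)phenyl]chroman-4-one
Conditions: Pd(OCOCF3)2 (5 mol %), (R)-t-BuPyOx [(R)-4-tert-butyl-2-(pyridin-2-yl)-4,5-dihydrooxazole] (6 mol %), NH4PF6 (30 mol %), H2O (5 equiv), 4 (2 equiv), ClCH2CH2Cl, 60 °C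
Reagents that add atoms: none
Why: Enantioselective palladium-catalysed conjugate addition of an arylboronic acid to a chromone, in which the cationic aryl–palladium PyOx complex stays divalent (so the C–Br bond is untouched), inserts the C2=C3 bond on the face dictated by the tert-butyl oxazoline, and protonation of the palladium enolate should give the 2S stereocentre.

**Step 5**
Reactants: 6 (2S)-6-bromo-2-[3,4-bis(tosyloxy)phenyl]chroman-4-one
Product: 9 methyl (2S,3S)-5-bromo-2-[3,4-bis(tosyloxy)phenyl]-2,3-dihydro-1-benzofuran-3-carboxylate (2,3-trans), via methyl enol ether 7 (not isolated), via trans C3 phenyliodanyl ketal 8 (not isolated)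
Conditions: PhI(OAc)2 (1.2 equiv), conc. H2SO4 (cat.), HC(OMe)3, 0 °C → rt; then H2O
Reagents that add atoms: trimethyl orthoformate, COC(OC)OC; water, O
Why: Acid and orthoformate convert ketone 6 into the methyl enol ether 7, electrophilic trivalent iodine adds to C3 on the face anti to ring C while methanol caps C4 to give the λ3-iodanyl ketal 8, and ring A carbon C4a then shifts from C4 to C3 with inversion as iodobenzene departs, the dimethoxycarbenium ion left at C4 being quenched to the methyl ester. This is the established trivalent-iodine (or trivalent-thallium) oxidative ring contraction of flavanones in trimethyl orthoformate, which is known to give trans methyl 2-aryl-2,3-dihydrobenzofuran-3-carboxylates. The five-membered ring is closed not by an exo or endo cyclisation but by a 1,2-aryl shift through a phenonium-type bridged transition state (formally a 3-exo-tet attack of C4a on C3), which contracts the pyranone by one atom. The new C3 centre is controlled by C2: anti iodination followed by invertive migration places the ester trans to ring C (3S), which is also the thermodynamically preferred arrangement at this epimerisable position, while C2 itself is not touched. The step needs ring A to migrate in preference to ring C (isoflavone formation) and to outrun elimination to the flavone or simple C3 methoxylation; O1 ortho to C4a raises the migratory aptitude of ring A, the two tosyloxy groups make ring C a poor migrating group and disfavour ionisation at C2, and ketalisation at C4 in the orthoformate medium opens the semipinacol-type pathway.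

**Step 6**
Reactants: 9 methyl (2S,3S)-5-bromo-2-[3,4-bis(tosyloxy)phenyl]-2,3-dihydro-1-benzofuran-3-carboxylate; 10 3,5-dimethoxystyrene
Product: 11 methyl (2S,3S)-5-[(E)-2-(3,5-dimethoxyphenyl)ethenyl]-2-[3,4-bis(tosyloxy)phenyl]-2,3-dihydro-1-benzofuran-3-carboxylate
Conditions: Pd(OAc)2 (5 mol %), P(o-tol)3 (10 mol %), Et3N, DMF, 100 °C
Reagents that add atoms: none
Why: Heck reaction of the aryl bromide with the styrene, whose syn carbopalladation and syn β-hydride elimination should give the E stilbene, with the aryl tosylates inert to the triarylphosphine catalyst and the trans ester being the stable C3 epimer under amine base.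

**Step 7**
Reactants: 11 methyl (2S,3S)-5-[(E)-2-(3,5-dimethoxyphenyl)ethenyl]-2-[3,4-bis(tosyloxy)phenyl]-2,3-dihydro-1-benzofuran-3-carboxylate
Product: 12 (2S,3S)-5-[(E)-2-(3,5-dimethoxyphenyl)ethenyl]-2-[3,4-bis(tosyloxy)phenyl]-2,3-dihydro-1-benzofuran-3-carboxylic acid
Conditions: Me3SnOH, ClCH2CH2Cl, 80 °C; then 1 M HCl
Reagents that add atoms: trimethyltin hydroxide, C[Sn](C)(C)O
Why: Trimethyltin hydroxide cleaves the methyl ester by a mild, essentially neutral acyl substitution that spares the aryl sulfonates and avoids strong base at the acidic C3–H.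

**Step 8**
Reactants: 12 (2S,3S)-5-[(E)-2-(3,5-dimethoxyphenyl)ethenyl]-2-[3,4-bis(tosyloxy)phenyl]-2,3-dihydro-1-benzofuran-3-carboxylic acid
Product: 13 1,3-dioxoisoindolin-2-yl (2S,3S)-5-[(E)-2-(3,5-dimethoxyphenyl)ethenyl]-2-[3,4-bis(tosyloxy)phenyl]-2,3-dihydro-1-benzofuran-3-carboxylate
Conditions: N-hydroxyphthalimide, N,N'-diisopropylcarbodiimide, DMAP (cat.), CH2Cl2, rt
Reagents that add atoms: N-hydroxyphthalimide, O=C1c2ccccc2C(=O)N1O
Why: Carbodiimide (Steglich-type) esterification with N-hydroxyphthalimide gives the redox-active ester needed for single-electron decarboxylation, and the C3 configuration is of no consequence because it is erased in the arylation.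

**Step 9**
Reactants: 14 1-iodo-3,5-dimethoxybenzene
Product: 16 (3,5-dimethoxyphenyl)zinc chloride (titrated THF solution), via arylmagnesium chloride 15 (not isolated)
Conditions: i-PrMgCl·LiCl, THF, 0 °C → rt; then ZnCl2 (THF), rt
Reagents that add atoms: zinc chloride, Cl[Zn]Cl
Why: Iodine–magnesium exchange with the turbo Grignard reagent followed by transmetalation to zinc is the standard preparation of an arylzinc chloride for Negishi-type coupling.

**Step 10**
Reactants: 13 1,3-dioxoisoindolin-2-yl (2S,3S)-5-[(E)-2-(3,5-dimethoxyphenyl)ethenyl]-2-[3,4-bis(tosyloxy)phenyl]-2,3-dihydro-1-benzofuran-3-carboxylate; 16 (3,5-dimethoxyphenyl)zinc chloride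
Product: 17 4-[(2S,3S)-3-(3,5-dimethoxyphenyl)-5-[(E)-2-(3,5-dimethoxyphenyl)ethenyl]-2,3-dihydro-1-benzofuran-2-yl]-1,2-phenylene bis(4-methylbenzenesulfonate)
Conditions: NiCl2·glyme (20 mol %), 4,4'-di-tert-butyl-2,2'-bipyridine (40 mol %), 16 (3 equiv), THF/DMF, rt; then 1 M HCl
Reagents that add atoms: none
Why: Nickel-catalysed decarboxylative Negishi-type arylation of a redox-active ester, in which single-electron reduction by low-valent nickel releases CO2 and a planar benzylic C3 radical that is captured by arylnickel and reductively eliminated on the face away from ring C at C2, so the 2,3-trans (3S) isomer should dominate while the aryl sulfonates stay inert to bipyridine-ligated nickel at room temperature.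

**Step 11**
Reactants: 17 4-[(2S,3S)-3-(3,5-dimethoxyphenyl)-5-[(E)-2-(3,5-dimethoxyphenyl)ethenyl]-2,3-dihydro-1-benzofuran-2-yl]-1,2-phenylene bis(4-methylbenzenesulfonate)
Product: 18 4-[(2S,3S)-3-(3,5-dihydroxyphenyl)-5-[(E)-2-(3,5-dihydroxyphenyl)ethenyl]-2,3-dihydro-1-benzofuran-2-yl]-1,2-phenylene bis(4-methylbenzenesulfonate)
Conditions: BBr3 (10 equiv), CH2Cl2, −78 °C → 0 °C; then H2O
Reagents that add atoms: none
Why: Boron tribromide ether cleavage removes the four aryl methyl groups by bromide attack at methyl, while the aryl sulfonates are inert and, by keeping ring C electron-poor, protect the benzylic C2–O1 bond from Lewis-acid ionisation so that both stereocentres should be retained.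

**Step 12**
Reactants: 18 4-[(2S,3S)-3-(3,5-dihydroxyphenyl)-5-[(E)-2-(3,5-dihydroxyphenyl)ethenyl]-2,3-dihydro-1-benzofuran-2-yl]-1,2-phenylene bis(4-methylbenzenesulfonate)
Product: 19 5-[(E)-2-[(2S,3S)-2-(3,4-dihydroxyphenyl)-3-(3,5-dihydroxyphenyl)-2,3-dihydro-1-benzofuran-5-yl]ethenyl]benzene-1,3-diol (CNP0207985.1)
Conditions: KOH (excess), degassed H2O/1,4-dioxane, 80 °C, Ar; then 1 M HCl to pH 3
Reagents that add atoms: none
Why: Alkaline sulfonate hydrolysis, in which hydroxide attacks sulfur with S–O cleavage to release the catechol, run in an alcohol-free and oxygen-free medium so that no alkyl tosylate can re-alkylate the phenoxides and the polyphenolate is not oxidised, with neither stereocentre acidic enough to epimerise.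

**Compound list**
1 | 4-bromocatechol | Oc1ccc(Br)cc1O | starting material
2 | 4-bromo-1,2-phenylene bis(4-methylbenzenesulfonate) | Brc1ccc(OS(=O)(=O)c2ccc(C)cc2)c(OS(=O)(=O)c2ccc(C)cc2)c1 | intermediate
3 | 4-(4,4,5,5-tetramethyl-1,3,2-dioxaborolan-2-yl)-1,2-phenylene bis(4-methylbenzenesulfonate) | CC1(C)OB(OC1(C)C)c1ccc(OS(=O)(=O)c2ccc(C)cc2)c(OS(=O)(=O)c2ccc(C)cc2)c1 | intermediate
4 | [3,4-bis(tosyloxy)phenyl]boronic acid | OB(O)c1ccc(OS(=O)(=O)c2ccc(C)cc2)c(OS(=O)(=O)c2ccc(C)cc2)c1 | intermediate
5 | 6-bromochromone (6-bromo-4H-chromen-4-one) | O=c1ccoc2ccc(Br)cc12 | starting material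
6 | (2S)-6-bromo-2-[3,4-bis(tosyloxy)phenyl]chroman-4-one | O=C1C[C@@H](c2ccc(OS(=O)(=O)c3ccc(C)cc3)c(OS(=O)(=O)c3ccc(C)cc3)c2)Oc2ccc(Br)cc21 | intermediate
7 | 6-bromo-4-methoxy-2-[3,4-bis(tosyloxy)phenyl]-2H-chromene, C2 configured as in 6 (2S) | COC1=C[C@@H](c2ccc(OS(=O)(=O)c3ccc(C)cc3)c(OS(=O)(=O)c3ccc(C)cc3)c2)Oc2ccc(Br)cc21 | intermediate (not isolated)
8 | 2,3-trans-3-[acetoxy(phenyl)-λ3-iodanyl]-6-bromo-4,4-dimethoxy-2-[3,4-bis(tosyloxy)phenyl]chromane, C2 configured as in 6 and iodine anti to ring C | COC1(OC)[C@H](I(OC(C)=O)c2ccccc2)[C@@H](c2ccc(OS(=O)(=O)c3ccc(C)cc3)c(OS(=O)(=O)c3ccc(C)cc3)c2)Oc2ccc(Br)cc21 | intermediate (not isolated)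
9 | methyl (2S,3S)-5-bromo-2-[3,4-bis(tosyloxy)phenyl]-2,3-dihydro-1-benzofuran-3-carboxylate (trans) | Brc1ccc2c(c1)[C@H](C(=O)OC)[C@@H](c1ccc(OS(=O)(=O)c3ccc(C)cc3)c(OS(=O)(=O)c3ccc(C)cc3)c1)O2 | intermediate
10 | 3,5-dimethoxystyrene | C=Cc1cc(OC)cc(OC)c1 | starting material
11 | methyl (2S,3S)-5-[(E)-2-(3,5-dimethoxyphenyl)ethenyl]-2-[3,4-bis(tosyloxy)phenyl]-2,3-dihydro-1-benzofuran-3-carboxylate | COc1cc(OC)cc(/C=C/c2ccc3c(c2)[C@H](C(=O)OC)[C@@H](c2ccc(OS(=O)(=O)c4ccc(C)cc4)c(OS(=O)(=O)c4ccc(C)cc4)c2)O3)c1 | intermediate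
12 | (2S,3S)-5-[(E)-2-(3,5-dimethoxyphenyl)ethenyl]-2-[3,4-bis(tosyloxy)phenyl]-2,3-dihydro-1-benzofuran-3-carboxylic acid | COc1cc(OC)cc(/C=C/c2ccc3c(c2)[C@H](C(=O)O)[C@@H](c2ccc(OS(=O)(=O)c4ccc(C)cc4)c(OS(=O)(=O)c4ccc(C)cc4)c2)O3)c1 | intermediate
13 | 1,3-dioxoisoindolin-2-yl (2S,3S)-5-[(E)-2-(3,5-dimethoxyphenyl)ethenyl]-2-[3,4-bis(tosyloxy)phenyl]-2,3-dihydro-1-benzofuran-3-carboxylate | COc1cc(OC)cc(/C=C/c2ccc3c(c2)[C@H](C(=O)ON2C(=O)c4ccccc4C2=O)[C@@H](c2ccc(OS(=O)(=O)c4ccc(C)cc4)c(OS(=O)(=O)c4ccc(C)cc4)c2)O3)c1 | intermediate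
14 | 1-iodo-3,5-dimethoxybenzene | COc1cc(I)cc(OC)c1 | starting material
15 | (3,5-dimethoxyphenyl)magnesium chloride (LiCl complex) | COc1cc(OC)cc([Mg]Cl)c1 | intermediate (not isolated)
16 | (3,5-dimethoxyphenyl)zinc chloride (THF solution) | COc1cc(OC)cc([Zn]Cl)c1 | intermediate
17 | 4-[(2S,3S)-3-(3,5-dimethoxyphenyl)-5-[(E)-2-(3,5-dimethoxyphenyl)ethenyl]-2,3-dihydro-1-benzofuran-2-yl]-1,2-phenylene bis(4-methylbenzenesulfonate) | COc1cc(OC)cc(/C=C/c2ccc3c(c2)[C@H](c2cc(OC)cc(OC)c2)[C@@H](c2ccc(OS(=O)(=O)c4ccc(C)cc4)c(OS(=O)(=O)c4ccc(C)cc4)c2)O3)c1 | intermediate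
18 | 4-[(2S,3S)-3-(3,5-dihydroxyphenyl)-5-[(E)-2-(3,5-dihydroxyphenyl)ethenyl]-2,3-dihydro-1-benzofuran-2-yl]-1,2-phenylene bis(4-methylbenzenesulfonate) | Oc1cc(O)cc(/C=C/c2ccc3c(c2)[C@H](c2cc(O)cc(O)c2)[C@@H](c2ccc(OS(=O)(=O)c4ccc(C)cc4)c(OS(=O)(=O)c4ccc(C)cc4)c2)O3)c1 | intermediate
19 | 5-[(E)-2-[(2S,3S)-2-(3,4-dihydroxyphenyl)-3-(3,5-dihydroxyphenyl)-2,3-dihydro-1-benzofuran-5-yl]ethenyl]benzene-1,3-diol (trans) | Oc1cc(O)cc(/C=C/c2ccc3c(c2)[C@H](c2cc(O)cc(O)c2)[C@@H](c2ccc(O)c(O)c2)O3)c1 | target

**Step count**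
Total: 12 steps. Longest linear sequence: 11 steps (steps 1–8 and 10–12, from 4-bromocatechol); step 9 prepares the arylzinc reagent.

**Steps most likely to fail**

Step 5. The ring contraction may be undercut by migration of ring C in place of ring A, by elimination of the iodane to the flavone, by simple methoxylation at C3, or by acid-promoted opening of the pyranone to the chalcone with erosion of the C2 configuration. The fallback sets out from 6 and returns at 9, and moves the same C4a shift onto a carbene. Compound 6 would be enolised at −78 °C with LiN(SiMe3)2 in THF and acylated with 2,2,2-trifluoroethyl trifluoroacetate to the 3-trifluoroacetyl ketone F1. Detrifluoroacetylative diazo transfer with methanesulfonyl azide and Et3N in MeCN would then give the 3-diazo ketone F2. Irradiation at 365 nm in methanol would trigger the Wolff rearrangement, C4a moving from C4 to C3 to give the ring-contracted ketene F3, which methanol traps. Any cis ester F4 formed on protonation would be equilibrated with DBU to the trans ester 9.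

Step 10. The benzylic C3 radical may dimerise or be reduced instead of being captured, capture may be insufficiently face-selective, and nickel may begin to insert into the aryl sulfonates. The fallback sets out from 13 and returns at 17, and separates radical generation from C–C bond formation. Copper-catalysed decarboxylative borylation of 13 (Cu(acac)2, B2pin2, LiOH·H2O, MgCl2, dioxane/DMF, rt) would give the trans C3 pinacol boronate F5, boron entering anti to ring C. A stereoretentive Suzuki–Miyaura coupling of this secondary benzylic boronate with iodide 14 (Pd2(dba)3, PPh3, Ag2O, DME, 85 °C) would then give 17.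

Step 12. Cleavage of the second sulfonate, which sits next to a phenoxide, is slow, and prolonged heating of the hexaphenolate in alkali invites air oxidation of the catechol and loss of material on isolation. The fallback sets out from 17 and returns at 19, and reverses the order of the two deprotections so that the basic step is run on a substrate with no free resorcinol phenols and the last operation is non-basic. Compound 17 would be detosylated with KOH in degassed H2O/1,4-dioxane at 80 °C to the catechol tetramethyl ether F6, which can be purified on silica. The four methyl ethers would then be removed with BCl3/n-Bu4NI in CH2Cl2 at −78 °C → 0 °C to give 19.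

**Further compounds**
F1 | step 5 | 6-bromo-3-(trifluoroacetyl)-2-[3,4-bis(tosyloxy)phenyl]chroman-4-one, C2 configured as in 6, C3 undefined (enolisable) | O=C1C(C(=O)C(F)(F)F)[C@@H](c2ccc(OS(=O)(=O)c3ccc(C)cc3)c(OS(=O)(=O)c3ccc(C)cc3)c2)Oc2ccc(Br)cc21
F2 | step 5 | 6-bromo-3-diazo-2-[3,4-bis(tosyloxy)phenyl]chroman-4-one, C2 configured as in 6 | O=C1C(=[N+]=[N-])[C@@H](c2ccc(OS(=O)(=O)c3ccc(C)cc3)c(OS(=O)(=O)c3ccc(C)cc3)c2)Oc2ccc(Br)cc21
F3 | step 5 | 5-bromo-3-(oxomethylidene)-2-[3,4-bis(tosyloxy)phenyl]-2,3-dihydro-1-benzofuran (ketene), C2 configured as in 6 | Brc1ccc2c(c1)C(=C=O)[C@@H](c1ccc(OS(=O)(=O)c3ccc(C)cc3)c(OS(=O)(=O)c3ccc(C)cc3)c1)O2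
F4 | step 5 | methyl (2S,3R)-5-bromo-2-[3,4-bis(tosyloxy)phenyl]-2,3-dihydro-1-benzofuran-3-carboxylate (cis) | Brc1ccc2c(c1)[C@@H](C(=O)OC)[C@@H](c1ccc(OS(=O)(=O)c3ccc(C)cc3)c(OS(=O)(=O)c3ccc(C)cc3)c1)O2
F5 | step 10 | 4-[(2S,3S)-5-[(E)-2-(3,5-dimethoxyphenyl)ethenyl]-3-(4,4,5,5-tetramethyl-1,3,2-dioxaborolan-2-yl)-2,3-dihydro-1-benzofuran-2-yl]-1,2-phenylene bis(4-methylbenzenesulfonate) (trans) | COc1cc(OC)cc(/C=C/c2ccc3c(c2)[C@H](B2OC(C)(C)C(C)(C)O2)[C@@H](c2ccc(OS(=O)(=O)c4ccc(C)cc4)c(OS(=O)(=O)c4ccc(C)cc4)c2)O3)c1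
F6 | step 12 | 4-[(2S,3S)-3-(3,5-dimethoxyphenyl)-5-[(E)-2-(3,5-dimethoxyphenyl)ethenyl]-2,3-dihydro-1-benzofuran-2-yl]benzene-1,2-diol | COc1cc(OC)cc(/C=C/c2ccc3c(c2)[C@H](c2cc(OC)cc(OC)c2)[C@@H](c2ccc(O)c(O)c2)O3)c1
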